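## Structural features

The target is a 2,3-dihydrobenzofuran: benzene ring A is fused to dihydrofuran ring B through C3a–C7a, with O1 on C7a. C2 and C3 are adjacent stereocentres, both R and cis. C2 carries O1, H and a 3-oxoprop-1-en-2-yl group (a 2-substituted acrolein bound through its α-carbon, Cα). C3 is a benzylic carbinol esterified with 3-methylbutanoic acid. C5, para to O1, carries a 1-(acyloxy)ethyl chain whose carbinol carbon is R and whose acyl group is (R)-2-methylbutanoyl. These two centres face each other across the ester link but are insulated from the ring pair by ring A, so neither pair can direct the other.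

The fragile groups are:
- the enal, a polymerisable Michael acceptor;
- both benzylic esters, which are activated toward ionisation by O1 (ortho-type for C3, para for the side chain);
- the C3 ester, which lies anti to C2–H and can be lost by elimination with aromatisation to a benzofuran;
- the epimerisable α-carbon of the 2-methylbutanoate.

The real difficulty is to set the cis C2/C3 pair in the absolute sense, independently of the remote centres, and to bring Cα to the aldehyde level without acid, strong base or nucleophiles late in the route. The feature exploited is that C2 (bonded to O1 and to the 1,1-disubstituted vinyl carbon Cα) stands next to the benzylic carbinol C3. This is the retron of a γ-aryloxyallyl metal adding to an ortho aldehyde within ring B. If the central allyl carbon carries boron, Cα is left metalated for formylation.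

## Logic of the disconnections

16 ⇒ 15: the bond between Cα and the formyl carbon is cut. The enal is the most reactive group and should appear last. The formyl carbon then comes from carbon monoxide and the precursor is a stable alkenyl iodide. The forward step must be a neutral carbonylation that tolerates an allylic aryl ether and two benzylic esters.

15 ⇒ 14: the Cα–I bond is exchanged for a Cα–B bond. Boron is what the ring-forming step leaves on Cα, so this joins the endgame to the key step. The forward step must replace boron by iodine at the same carbon without ester cleavage or iodination of ring A.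

14 ⇒ 12 + 13: the acyl C–O bond at C3 is cut. A free C3 hydroxyl would trap the later acylpalladium as a lactone, so the acyl group must be on before halogenation and carbonylation. This removes the second acyl unit as a commercial acid chloride. The forward step must acylate a hindered cis alcohol without elimination across C2–C3.

12 ⇒ 10: the C2–C3 and Cα–B bonds are cut and ring B is opened. One operation then creates the ring, the skeletal bond, both ring stereocentres and the handle on Cα, from a precursor with no stereochemistry in the ring region. The forward step must control the aldehyde face by catalyst, close cis, engage the allene and not the aldehyde with the boryl metal, and spare the ester.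

10 ⇒ 8 + 9: the acyl C–O bond of the side chain is cut. The chiral acid is thereby introduced after every strongly basic step and before the catalysis. The forward esterification must expose the allenyl ether to no free acid, must not epimerise the α-carbon of 9 and must leave the carbinol C–O bond untouched.

8 ⇒ 7: the aldehyde is traced back to a primary alcohol. An aldehyde cannot pass through the allene-forming base, so the oxidation level is raised afterwards. The forward oxidation must distinguish the primary from the secondary benzylic alcohol under non-acidic conditions.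

7 ⇒ 6: the allenyl ether is traced back to its propargyl isomer. The propargyl ether comes from a plain alkylation. The forward isomerisation needs strong base, so 6 must contain no carbonyl group and no ester.

6 ⇒ 4: the carbinol C–H bonds of both alcohols are cut. One hydride-transfer catalyst reduces the aldehyde and, enantioselectively, the ketone, so the first stereocentre arises from an achiral compound. The forward step needs catalyst control toward R and tolerance of the terminal alkyne.

4 ⇒ 2 + 3: the O–CH2 bond is cut. Alkylating the phenol before any reduction means no free para- or ortho-hydroxybenzylic alcohol (a quinone methide precursor) ever exists. The forward step is an O-alkylation of a hydrogen-bonded salicylaldehyde phenol.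

2 ⇒ 1: the aryl–CHO bond is cut. The two ortho positions of 1 are equivalent and the para position is blocked, so regiochemistry is not an issue. The forward step must formylate ortho to the phenol without touching the acetyl group.

## Other disconnections considered

Alternative 1: The cut is the C3–O bond of a cis-fused α-methylene-γ-butyrolactone A1, traced back to the bond between C3 and the future Cα in a cyclopropane. The substrate is tert-butyl 1-(iodomethyl)cyclopropanecarboxylate fused across C2–C3 of 5-bromobenzofuran, A2. In the forward step fac-Ir(ppy)3 under visible light reduces the C–I bond. The cyclopropylcarbinyl radical opens toward the benzylic C3 radical and creates the exocyclic methylene. Oxidation by the tetravalent iridium species gives the cation, which the ester oxygen captures.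
- In favour: cis fusion is enforced by the tether, which is better than the chosen plan, where cis closure rests on a transition-state preference. C2 would come from asymmetric cyclopropanation of a benzofuran, a better-precedented source of absolute configuration than the untested copper step.
- Against: Cα ends at the carboxyl level, locked to the C3 oxygen. Reaching 16 requires opening the lactone, reducing to the aldehyde level and acylating C3–O selectively, which is several protecting-group and redox operations on a reactive acrylate. The whole side chain must still be built from the aryl bromide (acetylation, asymmetric reduction, esterification).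
- Comparison: mechanistically the radical–polar crossover is plausible and the ring opening is well biased. On step economy it is clearly longer, roughly five steps to A2 and eight or more after A1, against ten in all for the chosen plan.

Alternative 2: The cut removes two bonds of ring A, C3a–C7a and C4–C5. The precursor is a 3-alkoxy-6-acetylpyridazine A4, whose alkoxy chain already holds C2, C3, the isovalerate, the silyl-protected 2-substituted allyl alcohol and a terminal alkyne. The forward step is an intramolecular inverse-demand cycloaddition of the alkyne across C3 and C6 of the pyridazine with loss of N2, giving A3.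
- In favour: both ring stereocentres come from the chiral pool and are fixed before any ring exists, so relative and absolute configuration are at least as secure as in the chosen plan and need no asymmetric catalysis. The position of the acetyl group on ring A is unambiguous, and the C3 ester and the oxidised C2 arm are already in place.
- Against: the sugar-derived fragment needs a long sequence of deoxygenations and chain adjustments. The cycloaddition of an unactivated alkyne needs strong heating, at which a propargylic, later benzylic, ester anti to C2–H may eliminate. After A3 the ketone reduction, esterification, desilylation and oxidation remain.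
- Comparison: the pericyclic step is mechanistically reliable and entropically helped by the short tether, which is a point in its favour. On step economy it is the longest of the four plans.

Alternative 3: The cut is O1–C7a. The precursor is the syn-diol A6, 1-[3-((1R,2R)-1,2-dihydroxy-3-methylbut-3-enyl)-4-fluorophenyl]ethanone. In the forward step K2CO3 in DMF lets the C2 alkoxide displace fluoride para to the acetyl group, giving A5.
- In favour: every step is established chemistry. The ring closure creates no stereocentre, so the cis relation follows stereospecifically from the syn-diol. This is more predictable than the chosen key step. A5 is a compact, robust intermediate.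
- Against: the isopropenyl methyl group must be oxidised to the aldehyde late, by allylic oxidation next to two ionisable benzylic esters and an allylic C2–H. The ketone must be reduced asymmetrically and the two hydroxyls acylated in a fixed order. The enantiopure syn-diol needs its own asymmetric step with a chemoselectivity problem between two alkenes.
- Comparison: the step count is about equal to that of the chosen plan, or one or two steps more. It is the safer plan mechanistically. The chosen plan is more convergent on function, because the ring-forming step also delivers the handle on Cα, whereas here that carbon needs a separate and less selective C–H oxidation.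

Key step: step 7

Remark 1: the sense of induction of a given bisphosphine enantiomer in the new cyclisation cannot be derived safely by analogy. The Ph-BPE enantiomer that leads to the (2R,3R) series is assigned from the first run.

Remark 2: (R)-2-methylbutanoic acid is taken as a purchasable single enantiomer. Paraformaldehyde, B2pin2, ICl and CO are treated as reagents and carry no number. Compound 2 can also be bought, which would save step 1.

Step 1
Reactants: 1 4-hydroxyacetophenone
Product: 2 5-acetyl-2-hydroxybenzaldehyde
Conditions: MgCl2, Et3N, (CH2O)n, MeCN, reflux; 1 M HCl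
Reagents that add atoms: paraformaldehyde (formaldehyde), C=O
Why: Magnesium-phenoxide-directed ortho-formylation (Casnati–Skattebøl): the chelated phenoxide is hydroxymethylated ortho and a second formaldehyde takes up hydride to give the salicylaldehyde. Both ortho positions are equivalent, the para position is blocked, and the aryl methyl ketone is not enolised by this weak base system.

Step 2
Reactants: 2 5-acetyl-2-hydroxybenzaldehyde; 3 propargyl bromide
Product: 4 5-acetyl-2-(prop-2-yn-1-yloxy)benzaldehyde
Conditions: K2CO3, DMF, rt
Reagents that add atoms: none
Why: Williamson ether synthesis on an acidic salicylaldehyde phenol with a reactive propargylic bromide. Capping the phenol here removes any later quinone methide pathway.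

Step 3
Reactants: 4 5-acetyl-2-(prop-2-yn-1-yloxy)benzaldehyde
Product: 6 (1R)-1-[3-(hydroxymethyl)-4-(prop-2-yn-1-yloxy)phenyl]ethan-1-ol, via hydroxymethyl ketone 5 (not isolated)
Conditions: RuCl(p-cymene)[(R,R)-TsDPEN] (1 mol%), HCO2H/Et3N (5:2), CH2Cl2, 30 °C
Reagents that add atoms: none
Why: Noyori asymmetric transfer hydrogenation: the aldehyde is reduced first, then the aryl methyl ketone. The (R,R)-diamine catalyst delivers hydride to the face that gives (R)-1-arylethanols through the CH/π-organised six-membered transition state. The remote alkyne is not a substrate for the saturated ruthenium hydride.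

Step 4
Reactants: 6 (1R)-1-[3-(hydroxymethyl)-4-(prop-2-yn-1-yloxy)phenyl]ethan-1-ol
Product: 7 (1R)-1-[3-(hydroxymethyl)-4-(propa-1,2-dien-1-yloxy)phenyl]ethan-1-ol
Conditions: KOtBu (2.3 equiv), THF, 0 °C to rt; H2O quench
Reagents that add atoms: none
Why: Base-mediated propargyl-to-allenyl ether isomerisation: tert-butoxide removes a propargylic proton and reprotonation at the alkyne terminus gives the aryloxyallene as the kinetic product. Both hydroxyls are carried as alkoxides, and the molecule holds no carbonyl group, ester or epimerisable centre at this stage.

Step 5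
Reactants: 7 (1R)-1-[3-(hydroxymethyl)-4-(propa-1,2-dien-1-yloxy)phenyl]ethan-1-ol
Product: 8 5-[(1R)-1-hydroxyethyl]-2-(propa-1,2-dien-1-yloxy)benzaldehyde
Conditions: Cu(MeCN)4OTf (5 mol%), 2,2'-bipyridine (5 mol%), TEMPO (5 mol%), N-methylimidazole (10 mol%), air, MeCN, rt
Reagents that add atoms: none
Why: Aerobic alcohol oxidation with a monovalent copper/TEMPO catalyst: this system oxidises primary benzylic alcohols quickly and leaves secondary alcohols essentially untouched for steric reasons, and it stops at the aldehyde. The mildly basic medium spares the acid-labile allenyl ether.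

Step 6
Reactants: 8 5-[(1R)-1-hydroxyethyl]-2-(propa-1,2-dien-1-yloxy)benzaldehyde; 9 (R)-2-methylbutanoic acid
Product: 10 (1R)-1-[3-formyl-4-(propa-1,2-dien-1-yloxy)phenyl]ethyl (2R)-2-methylbutanoate
Conditions: DCC, DMAP (10 mol%), CH2Cl2, 0 °C to rt (acid pre-activated before 8 is added)
Reagents that add atoms: none
Why: Steglich esterification: acylation occurs at oxygen, so the carbinol centre is retained. No acid chloride/amine pair is present, so the ketene route to α-epimerisation is avoided. Pre-activation keeps free carboxylic acid away from the allenyl ether.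

Step 7
Reactants: 10 (1R)-1-[3-formyl-4-(propa-1,2-dien-1-yloxy)phenyl]ethyl (2R)-2-methylbutanoate
Product: 12 (1R)-1-[(2R,3R)-3-hydroxy-2-[1-(4,4,5,5-tetramethyl-1,3,2-dioxaborolan-2-yl)ethenyl]-2,3-dihydro-1-benzofuran-5-yl]ethyl (2R)-2-methylbutanoate, via O-pinacolboryl ether 11 (not isolated)
Conditions: CuCl (5 mol%), Ph-BPE (6 mol%) of the enantiomeric series that gives (2R,3R)-12, NaOtBu (8 mol%), B2pin2 (1.15 equiv), THF, 0 °C to rt; pH 7 buffer
Reagents that add atoms: bis(pinacolato)diboron, CC1(C)OB(OC1(C)C)B1OC(C)(C)C(C)(C)O1
Why: Proposed new method: CuCl, NaOtBu and B2pin2 give a phosphine-bound monovalent copper boryl that adds across the terminal C=C of the aryloxyallene from the face away from the aryloxy group, placing boron on the central carbon and copper on CH2 as a (Z)-γ-aryloxyallylcopper; this adds through its oxygen-bearing carbon to the ortho aldehyde in a six-membered chair transition state, and B2pin2 turns the copper alkoxide over to the O-boryl ether 11, which is hydrolysed to 12 on work-up. The closest known reaction types are the intermolecular copper-catalysed enantioselective borylative coupling of monosubstituted allenes with aldehydes and the intramolecular γ-alkoxyallylstannane–aldehyde cyclisation to 2-vinyl-3-hydroxy cyclic ethers; neither is established for an aryloxyallene tethered to the aldehyde. Ring B closes in the 5-exo-trig mode with respect to the carbonyl group. C3 is controlled by the chiral bisphosphine, which must direct the allyl carbon to the Si face of the aldehyde. C2 is controlled by the transition state: the axial aryloxy group and the equatorial aldehyde aryl group are the two ends of ring A, so the chair is cis-fused to the forming five-membered ring and the borylvinyl group and the C3 oxygen emerge cis. The step needs the boryl copper to engage the allene and not the aldehyde, and needs C–C bond formation at the oxygen-bearing allyl terminus; the substrate secures the second point because any α-aryloxy allylcopper isomer equilibrates by 1,3-copper shift and only the CH2-bound form can reach the aldehyde through a small ring. The aldehyde is non-enolisable and the alkoxide is kept to a few mol%, so the side-chain centres are not at risk.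

Step 8
Reactants: 12 (1R)-1-[(2R,3R)-3-hydroxy-2-[1-(4,4,5,5-tetramethyl-1,3,2-dioxaborolan-2-yl)ethenyl]-2,3-dihydro-1-benzofuran-5-yl]ethyl (2R)-2-methylbutanoate; 13 isovaleryl chloride
Product: 14 (2R,3R)-5-[(1R)-1-{[(2R)-2-methylbutanoyl]oxy}ethyl]-2-[1-(4,4,5,5-tetramethyl-1,3,2-dioxaborolan-2-yl)ethenyl]-2,3-dihydro-1-benzofuran-3-yl 3-methylbutanoate
Conditions: pyridine, DMAP (10 mol%), CH2Cl2, 0 °C (on crude 12)
Reagents that add atoms: none
Why: DMAP-catalysed acylation of a secondary benzylic alcohol with an achiral acid chloride. It is run cold on crude material to forestall boron–oxygen chelation and base-induced elimination across C2–C3. No stereocentre is touched, and the alkenyl boronate is inert to these conditions.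

Step 9
Reactants: 14 (2R,3R)-5-[(1R)-1-{[(2R)-2-methylbutanoyl]oxy}ethyl]-2-[1-(4,4,5,5-tetramethyl-1,3,2-dioxaborolan-2-yl)ethenyl]-2,3-dihydro-1-benzofuran-3-yl 3-methylbutanoate
Product: 15 (2S,3R)-2-(1-iodoethenyl)-5-[(1R)-1-{[(2R)-2-methylbutanoyl]oxy}ethyl]-2,3-dihydro-1-benzofuran-3-yl 3-methylbutanoate
Conditions: NaOMe (1.1 equiv), THF/MeOH, −78 °C; ICl (1.05 equiv), −78 °C; aq. Na2S2O3
Reagents that add atoms: iodine monochloride, ClI
Why: Iododeboronation of an alkenyl pinacol boronate through its methoxy ate complex: electrophilic iodine replaces boron at the same carbon, and a 1,1-disubstituted alkene has no geometry to lose. One equivalent of methoxide at −78 °C is sequestered on boron and should spare both esters. The C2 descriptor changes only because iodine raises the CIP rank of the vinyl carbon.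

Step 10
Reactants: 15 (2S,3R)-2-(1-iodoethenyl)-5-[(1R)-1-{[(2R)-2-methylbutanoyl]oxy}ethyl]-2,3-dihydro-1-benzofuran-3-yl 3-methylbutanoate
Product: 16 (2R,3R)-5-[(1R)-1-{[(2R)-2-methylbutanoyl]oxy}ethyl]-2-(3-oxoprop-1-en-2-yl)-2,3-dihydro-1-benzofuran-3-yl 3-methylbutanoate
Conditions: Pd(PPh3)4 (5 mol%), CO (3 atm), Bu3SnH (1.1 equiv, slow addition), THF, 50 °C
Reagents that add atoms: carbon monoxide, [C-]#[O+]
Why: Palladium-catalysed formylation of an alkenyl iodide (Stille-type reductive carbonylation): oxidative addition to zerovalent palladium, CO insertion to the acylpalladium, and hydride transfer from tin release the enal. The medium is neutral and base-free, as the benzylic esters and the product require. Slow hydride addition under CO pressure favours insertion over direct reduction.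

Compound list
1 | 4-hydroxyacetophenone | CC(=O)c1ccc(O)cc1 | starting material
2 | 5-acetyl-2-hydroxybenzaldehyde | CC(=O)c1ccc(O)c(C=O)c1 | intermediate
3 | propargyl bromide (3-bromoprop-1-yne) | C#CCBr | starting material
4 | 5-acetyl-2-(prop-2-yn-1-yloxy)benzaldehyde | CC(=O)c1ccc(OCC#C)c(C=O)c1 | intermediate
5 | 1-[3-(hydroxymethyl)-4-(prop-2-yn-1-yloxy)phenyl]ethan-1-one | CC(=O)c1ccc(OCC#C)c(CO)c1 | intermediate
6 | (1R)-1-[3-(hydroxymethyl)-4-(prop-2-yn-1-yloxy)phenyl]ethan-1-ol | OCc1cc(ccc1OCC#C)[C@@H](C)O | intermediate
7 | (1R)-1-[3-(hydroxymethyl)-4-(propa-1,2-dien-1-yloxy)phenyl]ethan-1-ol | OCc1cc(ccc1OC=C=C)[C@@H](C)O | intermediate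
8 | 5-[(1R)-1-hydroxyethyl]-2-(propa-1,2-dien-1-yloxy)benzaldehyde | O=Cc1cc(ccc1OC=C=C)[C@@H](C)O | intermediate
9 | (R)-2-methylbutanoic acid | OC(=O)[C@H](C)CC | starting material
10 | (1R)-1-[3-formyl-4-(propa-1,2-dien-1-yloxy)phenyl]ethyl (2R)-2-methylbutanoate | O=Cc1cc(ccc1OC=C=C)[C@@H](C)OC(=O)[C@H](C)CC | intermediate
11 | (1R)-1-[(2R,3R)-3-[(4,4,5,5-tetramethyl-1,3,2-dioxaborolan-2-yl)oxy]-2-[1-(4,4,5,5-tetramethyl-1,3,2-dioxaborolan-2-yl)ethenyl]-2,3-dihydro-1-benzofuran-5-yl]ethyl (2R)-2-methylbutanoate | C=C(B1OC(C)(C)C(C)(C)O1)[C@H]1Oc2ccc([C@@H](C)OC(=O)[C@H](C)CC)cc2[C@H]1OB1OC(C)(C)C(C)(C)O1 | intermediate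
12 | (1R)-1-[(2R,3R)-3-hydroxy-2-[1-(4,4,5,5-tetramethyl-1,3,2-dioxaborolan-2-yl)ethenyl]-2,3-dihydro-1-benzofuran-5-yl]ethyl (2R)-2-methylbutanoate (2,3-cis) | C=C(B1OC(C)(C)C(C)(C)O1)[C@H]1Oc2ccc([C@@H](C)OC(=O)[C@H](C)CC)cc2[C@H]1O | intermediate
13 | isovaleryl chloride (3-methylbutanoyl chloride) | CC(C)CC(=O)Cl | starting material
14 | (2R,3R)-5-[(1R)-1-{[(2R)-2-methylbutanoyl]oxy}ethyl]-2-[1-(4,4,5,5-tetramethyl-1,3,2-dioxaborolan-2-yl)ethenyl]-2,3-dihydro-1-benzofuran-3-yl 3-methylbutanoate | C=C(B1OC(C)(C)C(C)(C)O1)[C@H]1Oc2ccc([C@@H](C)OC(=O)[C@H](C)CC)cc2[C@H]1OC(=O)CC(C)C | intermediate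
15 | (2S,3R)-2-(1-iodoethenyl)-5-[(1R)-1-{[(2R)-2-methylbutanoyl]oxy}ethyl]-2,3-dihydro-1-benzofuran-3-yl 3-methylbutanoate (2,3-cis) | C=C(I)[C@H]1Oc2ccc([C@@H](C)OC(=O)[C@H](C)CC)cc2[C@H]1OC(=O)CC(C)C | intermediate
16 | (2R,3R)-5-[(1R)-1-{[(2R)-2-methylbutanoyl]oxy}ethyl]-2-(3-oxoprop-1-en-2-yl)-2,3-dihydro-1-benzofuran-3-yl 3-methylbutanoate (CNP0154159.2) | C=C(C=O)[C@H]1Oc2ccc([C@@H](C)OC(=O)[C@H](C)CC)cc2[C@H]1OC(=O)CC(C)C | target

Total step count: 10. Longest linear sequence: 10 steps (1 to 16); the route is linear, with 3, 9 and 13 entering as purchased reagents.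

Least certain steps

Step 7 (key step, proposed new method). The most likely failures are:
- 1,2-addition of the boryl copper to the aldehyde in competition with allene insertion;
- insufficient facial selectivity, which would give diastereomers that differ only in the relation of the ring pair to the remote side-chain centres and would be hard to separate;
- closure through a boat-like transition state to the trans isomer;
- protonation of the allylcopper before cyclisation.

The fallback uses known reactions only, sets out from 6 and returns to the route at 16.
- TEMPO/PhI(OAc)2 should oxidise only the primary alcohol of 6, giving 5-[(1R)-1-hydroxyethyl]-2-(prop-2-yn-1-yloxy)benzaldehyde F1.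
- DCC/DMAP esterification with 9 gives (1R)-1-[3-formyl-4-(prop-2-yn-1-yloxy)phenyl]ethyl (2R)-2-methylbutanoate F2.
- Ph3PAuNTf2-catalysed Markovnikov hydration of the terminal alkyne in aqueous dioxane gives (1R)-1-[3-formyl-4-(2-oxopropoxy)phenyl]ethyl (2R)-2-methylbutanoate F3.
- Proline-catalysed 5-enolexo aldolisation, a known route to cis-2-acyl-3-hydroxy-2,3-dihydrobenzofurans, forms C2–C3 and gives (1R)-1-[(2S,3R)-2-acetyl-3-hydroxy-2,3-dihydro-1-benzofuran-5-yl]ethyl (2R)-2-methylbutanoate F4. The proline enantiomer is chosen for the 3R series.
- Methylenation of the ketone with Cp2Ti(CH2)(Cl)AlMe2 gives (1R)-1-[(2R,3R)-3-hydroxy-2-(prop-1-en-2-yl)-2,3-dihydro-1-benzofuran-5-yl]ethyl (2R)-2-methylbutanoate F5.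
- Acylation with 13 (pyridine, DMAP) gives (2R,3R)-5-[(1R)-1-{[(2R)-2-methylbutanoyl]oxy}ethyl]-2-(prop-1-en-2-yl)-2,3-dihydro-1-benzofuran-3-yl 3-methylbutanoate F6.
- SeO2 in dioxane at 70 °C oxidises the allylic methyl group to the aldehyde, giving 16.

Step 9. The likely failures are methanolysis of an ester or base-induced elimination across C2–C3 while the ate complex forms, and electrophilic iodination of electron-rich ring A by ICl. The fallback sets out from 14 and returns at 15. Aqueous KHF2 in MeOH converts the boronate into the potassium trifluoroborate of 14 F12. NaI with chloramine-T (TsNClNa) in aqueous THF then replaces boron by iodine without alkoxide or a strong iodine electrophile.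

Step 10. The likely failures are hydride transfer to the alkenylpalladium before CO insertion (loss of iodine without carbonylation), β-aryloxy elimination from the alkenylpalladium with opening of ring B, and conjugate reduction of the product by tin hydride. The fallback sets out from 15 and returns at 16. Stille coupling with (tributylstannyl)methanol under Pd(PPh3)4 in dioxane gives (2R,3R)-2-(3-hydroxyprop-1-en-2-yl)-5-[(1R)-1-{[(2R)-2-methylbutanoyl]oxy}ethyl]-2,3-dihydro-1-benzofuran-3-yl 3-methylbutanoate F13. MnO2 in CH2Cl2 oxidises the allylic alcohol to the enal.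

Step 5. The likely failures are incomplete chemoselectivity (co-oxidation of the secondary alcohol), copper-induced decomposition of the allenyl ether, and acid-catalysed addition of the ortho hydroxymethyl group to the allene while 7 is handled. The fallback sets out from 7 and returns at 10.
- TBSCl/imidazole at 0 °C silylates the primary hydroxyl, giving (1R)-1-[3-({[tert-butyl(dimethyl)silyl]oxy}methyl)-4-(propa-1,2-dien-1-yloxy)phenyl]ethan-1-ol F9.
- DCC/DMAP esterification with 9 gives (1R)-1-[3-({[tert-butyl(dimethyl)silyl]oxy}methyl)-4-(propa-1,2-dien-1-yloxy)phenyl]ethyl (2R)-2-methylbutanoate F10.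
- TBAF in THF at 0 °C gives (1R)-1-[3-(hydroxymethyl)-4-(propa-1,2-dien-1-yloxy)phenyl]ethyl (2R)-2-methylbutanoate F11.
- MnO2 oxidises the now unique benzylic alcohol to 10.

Step 4. The likely failures are stalling of the isomerisation because the two alkoxides buffer the base, over-isomerisation to the prop-1-ynyl ether if forcing conditions are then used, and addition of the ortho alkoxide to the allene. The fallback sets out from 6 and returns at 7. Excess TBSCl/imidazole gives the bis(tert-butyldimethylsilyl) ether of 6 F7. Catalytic KOtBu in THF then isomerises the ether with no alkoxide present, giving the bis(tert-butyldimethylsilyl) ether of 7 F8. TBAF removes both silyl groups to give 7.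

Further compounds
F1 | step 7 | 5-[(1R)-1-hydroxyethyl]-2-(prop-2-yn-1-yloxy)benzaldehyde | O=Cc1cc(ccc1OCC#C)[C@@H](C)O
F2 | step 7 | (1R)-1-[3-formyl-4-(prop-2-yn-1-yloxy)phenyl]ethyl (2R)-2-methylbutanoate | O=Cc1cc(ccc1OCC#C)[C@@H](C)OC(=O)[C@H](C)CC
F3 | step 7 | (1R)-1-[3-formyl-4-(2-oxopropoxy)phenyl]ethyl (2R)-2-methylbutanoate | O=Cc1cc(ccc1OCC(C)=O)[C@@H](C)OC(=O)[C@H](C)CC
F4 | step 7 | (1R)-1-[(2S,3R)-2-acetyl-3-hydroxy-2,3-dihydro-1-benzofuran-5-yl]ethyl (2R)-2-methylbutanoate | CC(=O)[C@H]1Oc2ccc([C@@H](C)OC(=O)[C@H](C)CC)cc2[C@H]1O
F5 | step 7 | (1R)-1-[(2R,3R)-3-hydroxy-2-(prop-1-en-2-yl)-2,3-dihydro-1-benzofuran-5-yl]ethyl (2R)-2-methylbutanoate | C=C(C)[C@H]1Oc2ccc([C@@H](C)OC(=O)[C@H](C)CC)cc2[C@H]1O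
F6 | step 7 | (2R,3R)-5-[(1R)-1-{[(2R)-2-methylbutanoyl]oxy}ethyl]-2-(prop-1-en-2-yl)-2,3-dihydro-1-benzofuran-3-yl 3-methylbutanoate | C=C(C)[C@H]1Oc2ccc([C@@H](C)OC(=O)[C@H](C)CC)cc2[C@H]1OC(=O)CC(C)C
F7 | step 4 | bis(tert-butyldimethylsilyl) ether of 6 | CC(C)(C)[Si](C)(C)OCc1cc(ccc1OCC#C)[C@@H](C)O[Si](C)(C)C(C)(C)C
F8 | step 4 | bis(tert-butyldimethylsilyl) ether of 7 | CC(C)(C)[Si](C)(C)OCc1cc(ccc1OC=C=C)[C@@H](C)O[Si](C)(C)C(C)(C)C
F9 | step 5 | (1R)-1-[3-({[tert-butyl(dimethyl)silyl]oxy}methyl)-4-(propa-1,2-dien-1-yloxy)phenyl]ethan-1-ol | CC(C)(C)[Si](C)(C)OCc1cc(ccc1OC=C=C)[C@@H](C)O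
F10 | step 5 | (1R)-1-[3-({[tert-butyl(dimethyl)silyl]oxy}methyl)-4-(propa-1,2-dien-1-yloxy)phenyl]ethyl (2R)-2-methylbutanoate | CC(C)(C)[Si](C)(C)OCc1cc(ccc1OC=C=C)[C@@H](C)OC(=O)[C@H](C)CC
F11 | step 5 | (1R)-1-[3-(hydroxymethyl)-4-(propa-1,2-dien-1-yloxy)phenyl]ethyl (2R)-2-methylbutanoate | OCc1cc(ccc1OC=C=C)[C@@H](C)OC(=O)[C@H](C)CC
F12 | step 9 | potassium trifluoroborate of 14 | C=C([B-](F)(F)F)[C@H]1Oc2ccc([C@@H](C)OC(=O)[C@H](C)CC)cc2[C@H]1OC(=O)CC(C)C.[K+]
F13 | step 10 | (2R,3R)-2-(3-hydroxyprop-1-en-2-yl)-5-[(1R)-1-{[(2R)-2-methylbutanoyl]oxy}ethyl]-2,3-dihydro-1-benzofuran-3-yl 3-methylbutanoate | C=C(CO)[C@H]1Oc2ccc([C@@H](C)OC(=O)[C@H](C)CC)cc2[C@H]1OC(=O)CC(C)C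
A1 | alternative 1 | cis-fused α-methylene-γ-butyrolactone on 5-bromo-2,3-dihydrobenzofuran (lactone oxygen on C3) | C=C1[C@H]2Oc3ccc(Br)cc3[C@H]2OC1=O
A2 | alternative 1 | tert-butyl 1-(iodomethyl)cyclopropanecarboxylate fused across C2–C3 of 5-bromobenzofuran (ester exo; the configuration at the quaternary carbon is immaterial for the ring opening) | IC[C@@]1(C(=O)OC(C)(C)C)[C@H]2Oc3ccc(Br)cc3[C@H]21
A3 | alternative 2 | (2R,3R)-5-acetyl-2-[3-(tert-butyldimethylsilyloxy)prop-1-en-2-yl]-2,3-dihydro-1-benzofuran-3-yl 3-methylbutanoate | C=C(CO[Si](C)(C)C(C)(C)C)[C@H]1Oc2ccc(C(C)=O)cc2[C@H]1OC(=O)CC(C)C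
A4 | alternative 2 | 6-acetylpyridazin-3-yl ether of the alkynyl chain bearing the isovalerate and the silyl-protected 2-substituted allyl alcohol | C=C(CO[Si](C)(C)C(C)(C)C)[C@@H](Oc1ccc(C(C)=O)nn1)[C@H](OC(=O)CC(C)C)C#C
A5 | alternative 3 | (2R,3R)-5-acetyl-2-(prop-1-en-2-yl)-2,3-dihydro-1-benzofuran-3-ol (2,3-cis) | C=C(C)[C@H]1Oc2ccc(C(C)=O)cc2[C@H]1O
A6 | alternative 3 | 1-[3-((1R,2R)-1,2-dihydroxy-3-methylbut-3-enyl)-4-fluorophenyl]ethanone (syn-diol) | C=C(C)[C@@H](O)[C@H](O)c1cc(C(C)=O)ccc1F
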